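## Analysis of the target

Numbering follows the benzofuranone: O1, C2 (lactone carbonyl), C3 (vinyl CH), C3a, C4 (gem-dimethyl), C5, C6 (ester-bearing CH), C7, C7a (methyl and O1).

Compound 12 is the hexadecanoate of (−)-loliolide. A cyclohexane (ring A: C3a, C4, C5, C6, C7, C7a) is fused along C3a–C7a to a butenolide (ring B: O1, C2, C3, C3a, C7a), with the C3=C3a double bond exocyclic to ring A. C4, C3a and C7a are three contiguous fully substituted carbons. There are two stereocentres, C6 (S) and C7a (R), 1,3-related across C7, with the C6 oxygen trans to O1 and cis to the C7a methyl. The flat butenolide holds O1 pseudo-equatorial, so the C7a methyl is axial and the C6 oxygen is axial on the same face as this methyl and the axial C4 methyl. This is the crowded position, so C6 has to be set kinetically. Sensitive points are the two ester linkages and the tertiary C7a–O1 bond. In any C6 ketone this bond is β to the carbonyl, and once C3a is trigonal a retro-oxa-Michael opening gives an achiral dienone acid. The difficulty is therefore the oxygenated quaternary stereocentre C7a in a congested setting and its relay to C6. The strategy rests on a hidden symmetry of ring A: leaving out one C4 methyl, its substituents are those of 3,5-dimethylphenol with a two-carbon acid in the para position. The phenol oxygen maps onto the C6 oxygen, the two meta methyls onto the methyls at C4 and C7a, and the para carbon onto C3a.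

## Retrosynthetic reasoning

**12 to 10 and 11.** The ester C–O bond at C6 is cut first. The C16 chain adds no structural help earlier and is best kept away from hydride and strong base. The forward step has to acylate a hindered axial secondary alcohol without disturbing the butenolide.

**10 to 9.** The C6–H bond is formed by reducing the C6 ketone at the butenolide stage. Only there is ring A locked in one chair, with the C7a methyl and one C4 methyl axial on the same face, so a bulky hydride must come from the other face. On a saturated, cis-fused precursor ring A can choose between two chairs that predict opposite outcomes. The forward step has to be a fast, low-temperature reduction, because 9 would racemise by ring opening if it met base.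

**9 to 7, through 8.** The C3=C3a double bond comes from β-elimination of the C3a methoxy group. The direction is unambiguous because C4 and C7a carry no hydrogen. Acid-induced loss from a free C6 ketone is avoided for three reasons:
- the C7a–O1 bond, β to the ketone, would open more easily than the methoxy group leaves;
- a cation at C3a between two quaternary carbons invites methyl shifts;
- after the elimination, any ring opening destroys the only stereocentre.

The elimination is therefore run from the lactone enolate while the ketone is masked as the enol ether 7, with its double bond towards C5. This is the form in which the preceding conjugate addition delivers the ketone anyway.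

**7 to 6.** The C4–CH3 bond is cut. This methyl is the one carbon an aromatic precursor cannot carry. It is added as a soft methyl nucleophile to the one enone left in 6, and the enolate is trapped on oxygen.

**6 to 5 (key disconnection).** The O1–C7a bond of ring B is cut. In 5 the two enone arms are enantiotopic. Adding the side-chain acid to one of them fixes C7a and, since the five-membered ring can only be cis-fused, C3a as well. This gives both rings and the absolute configuration from an achiral compound in one operation. The forward reaction must be catalyst-controlled and kept under kinetic control.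

**5 to 4.** The C3a–O(methyl) bond is cut, which is an oxidative dearomatisation in reverse. The para carbon of the phenol becomes the quaternary C3a, and the methoxy group is the placeholder for the later double bond.

**4 to 3 to 1 and 2.** The aryl–carbon bond para to the hydroxyl is cut. Hydroxyalkylation of 1 with 2 followed by benzylic deoxygenation supplies the two-carbon acid in the right oxidation state, with no protecting groups.

## Alternatives that were turned down

**Alternative 1: iron-hydride radical cyclisation.**
- Disconnection: the C4–C3a bond of ring A, back to the open-chain ynoate A2, which carries both stereocentres and an isopropenyl end.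
- Forward key step: the iron hydride from Fe(acac)3 and PhSiH3 transfers a hydrogen atom to the terminal alkene carbon. The tertiary C4 radical adds 6-exo-dig to the β-carbon (C3a) of the ynoate. The vinyl radical is reduced to the alkylidene ester A1, which would lactonise through the C7a hydroxyl.
- For: a nucleophilic tertiary radical and an electron-poor alkyne are polarity-matched. The quaternary C4 is formed without regard to crowding, and the palmitate survives the neutral conditions. On the making of C4 this route is stronger than a cuprate addition next to a quaternary carbon.
- Against: A2 needs two stereocentres set in an open chain by two separate controlling operations. One is a tertiary propargylic carbinol, for which 1,3-induction from C6 is weak. The bent vinyl radical gives no reliable control of alkylidene geometry, and only the Z ester can lactonise. Hydride reduction of the ynoate can compete.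
- Comparison: the chosen route offers instead one catalytic stereo-determining event on an achiral, flat precursor made in three steps, with C6 following by substrate control.

**Alternative 2: hetero-Pauson–Khand cyclocarbonylation.**
- Disconnection: C3a–C7a, C2–C3 and C2–O1 together, back to the ynone A4 and carbon monoxide.
- Forward key step: the methyl ketone and the terminal alkyne couple oxidatively at a low-valent metal carbonyl (Mo(CO)6 or Ru3(CO)12). CO insertion and reductive elimination give the silyl-protected butenolide A3.
- For: it forms the most bonds in one step, delivers ring B in its final oxidation state and needs a precursor with a single stereocentre. The gem-dimethyl group favours ring closure. In convergency it is stronger than the chosen route.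
- Against: carbonylative coupling of a ketone that closes a six-membered carbocycle lies at the edge of this reaction's scope, and terminal alkynes tend to oligomerise. C7a would depend on 1,3-induction from C6. The C6 configuration in A3 is the wrong one for the target. Its equatorial C–O bond cannot be inverted by substitution, because the axial trajectory is screened by two axial methyls. The end-game therefore needs desilylation, oxidation to 9, reduction and acylation.
- Comparison: the chosen route reaches 9 with C7a already secured by a catalyst rather than by a remote substituent.

**Alternative 3: carbenoid C–H insertion.**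
- Disconnection: the C3–C3a bond, back to the diazomalonate A6, the C7a ester of a 1,3,3-trimethylcyclohexane-1,5-diol monopalmitate.
- Forward key step: with Rh2(OAc)4 the carbenoid inserts 1,5 into a C3a–H bond and gives the cis-fused lactone A5. Palladium-catalysed decarboxylation–dehydrogenation of the allyl ester would then introduce the C3=C3a double bond.
- For: both stereocentres are set beforehand on a ring, where relative configuration is easy to control. The insertion retains configuration and can only give the cis lactone. On precedent for its key step this route is stronger than the chosen one.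
- Against: the C7a oxygen offers two five-membered insertions. The C3a–H bonds lie between two quaternary carbons. The C7–H bonds are more accessible, though deactivated by the neighbouring acyloxy carbon. The enantiopure diol has to be made or resolved, and a hindered tertiary alcohol has to be malonylated and diazotised.
- Comparison: the sequence is clearly longer. The chosen route offers brevity and absolute stereocontrol from an aromatic feedstock, and accepts a less precedented key step in exchange.

Key step: step 4

Assumption: the sense of induction of the bifunctional catalyst on 5 cannot be foreseen with confidence; the quinine-derived catalyst is written, and its quinidine-derived pseudoenantiomer is to be used instead if that is the one leading to the (3aR,7aR) lactone 6.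

## Route

Step 1
Reactants: 1 3,5-dimethylphenol; 2 glyoxylic acid (50% aqueous solution)
Product: 3 rac-2-hydroxy-2-(4-hydroxy-2,6-dimethylphenyl)acetic acid
Conditions: NaOH (2.2 equiv), H2O, 25–40 °C; then HCl to pH 1, crystallisation
Reagents that add atoms: none
Why: Alkaline hydroxyalkylation of a phenol with glyoxylic acid (the reaction type used for 4-hydroxymandelic acids): the phenoxide attacks the aldehyde carbon through the para position, which both methyl groups activate; ortho isomers are to be removed by crystallisation, and the new stereocentre is deleted in step 2.

Step 2
Reactants: 3 rac-2-hydroxy-2-(4-hydroxy-2,6-dimethylphenyl)acetic acid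
Product: 4 2-(4-hydroxy-2,6-dimethylphenyl)acetic acid
Conditions: Et3SiH (3 equiv), CF3CO2H, CH2Cl2, 0 °C to rt
Reagents that add atoms: none
Why: Ionic hydrogenation of a benzylic alcohol: acid ionises the C–OH bond, assisted by the para hydroxyl and the two ortho methyls, and the silane transfers hydride to the benzylic cation; phenol and carboxylic acid are inert, and excess silane suppresses arylation of the cation.

Step 3
Reactants: 4 2-(4-hydroxy-2,6-dimethylphenyl)acetic acid
Product: 5 2-(1-methoxy-2,6-dimethyl-4-oxocyclohexa-2,5-dien-1-yl)acetic acid
Conditions: PhI(OAc)2 (1.1 equiv), MeOH, 0 °C; cold work-up without base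
Reagents that add atoms: methanol, CO
Why: Oxidative dearomatisation of a para-substituted phenol with a trivalent iodine reagent: the phenol is activated on oxygen by ligand exchange and the solvent attacks the para carbon to give the 4-methoxycyclohexa-2,5-dienone; a spiro β-lactone from the side-chain acid is too strained to compete, and the methyl groups on both β-carbons slow spontaneous lactonisation of 5.

Step 4
Reactants: 5 2-(1-methoxy-2,6-dimethyl-4-oxocyclohexa-2,5-dien-1-yl)acetic acid
Product: 6 (3aR,7aR)-3a-methoxy-4,7a-dimethyl-3,3a,7,7a-tetrahydro-1-benzofuran-2,6-dione
Conditions: N-[3,5-bis(trifluoromethyl)phenyl]-N′-[(8α,9S)-6′-methoxycinchonan-9-yl]thiourea (10 mol%), toluene/CH2Cl2, −20 °C; cold filtration through silica to remove the catalyst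
Reagents that add atoms: none
Why: Proposed new method: the quinuclidine nitrogen of the catalyst deprotonates the carboxylic acid of 5, while the thiourea N–H bonds and the resulting ammonium ion hydrogen-bond to the dienone carbonyl, so the carboxylate is held over one of the two enantiotopic enone arms and adds to its methyl-bearing β-carbon, after which the ammonium ion protonates the enolate at C7 and the catalyst is released. The closest known reaction type is the organocatalytic desymmetrising intramolecular oxa-Michael addition of alcohols to 4,4-disubstituted cyclohexa-2,5-dienones (cinchona amine–thiourea or chiral phosphoric acid), and lactonisation of (4-oxocyclohexa-2,5-dienyl)acetic acids onto an unsubstituted β-carbon is known in racemic form; new here are the carboxylate nucleophile under enantiocontrol and the fully substituted acceptor carbon. Ring B closes 5-exo-trig through O1–C7a, the only mode a two-atom tether allows. C7a is set by the catalyst's choice between the enantiotopic β-carbons, and C3a becomes stereogenic in the same event with its configuration dictated by the requirement that the γ-lactone be cis-fused. The step needs enantiotopic-group selectivity under kinetic control, because the addition is reversible through β-elimination of the carboxylate; low temperature, a non-polar medium and prompt removal of the amine serve this. The substrate helps in that the methoxy group cannot act as a nucleophile, no second acid is present to attack the remaining enone, and the β-methyl groups hold back the uncatalysed background reaction.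

Step 5
Reactants: 6 (3aR,7aR)-3a-methoxy-4,7a-dimethyl-3,3a,7,7a-tetrahydro-1-benzofuran-2,6-dione
Product: 7 (3aR,7aR)-3a-methoxy-4,4,7a-trimethyl-6-[(trimethylsilyl)oxy]-3a,4,7,7a-tetrahydro-1-benzofuran-2(3H)-one
Conditions: Me2CuLi (from CuBr·SMe2 and MeLi), Me3SiCl, THF, −78 to −40 °C; Et3N, pentane, filtration, crude product used directly
Reagents that add atoms: lithium dimethylcuprate, [Li+].C[Cu-]C; chlorotrimethylsilane, C[Si](C)(C)Cl
Why: Chlorosilane-accelerated conjugate addition of a Gilman cuprate to a β,β-disubstituted enone: methyl is the smallest transferable group, the silyl chloride speeds the addition and traps the enolate on oxygen, which fixes the enol double bond between C5 and C6, away from the C7a–O1 bond; C4 becomes a gem-dimethyl carbon, so no stereocentre arises, and the lactone is not attacked by the cuprate.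

Step 6
Reactants: 7 (3aR,7aR)-3a-methoxy-4,4,7a-trimethyl-6-[(trimethylsilyl)oxy]-3a,4,7,7a-tetrahydro-1-benzofuran-2(3H)-one
Product: 9 (7aR)-4,4,7a-trimethyl-5,7a-dihydro-1-benzofuran-2,6(4H,7H)-dione, via butenolide trimethylsilyl enol ether 8 (not isolated)
Conditions: LiN(i-Pr)2 (1.2 equiv), THF, −78 to −10 °C; then poured into cold 1 M HCl/THF, 0 °C
Reagents that add atoms: none
Why: E1cB elimination of a β-alkoxy lactone: the amide base removes a C3 proton and the lactone enolate expels methoxide from C3a, where only the C3=C3a alkene can form because C4 and C7a bear no hydrogen; the silyl enol ether keeps C7 non-acidic during the basic phase, so the C7a–O1 bond cannot be lost by β-elimination, and the acidic quench unmasks the ketone without exposing 9 to base, leaving C7a untouched.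

Step 7
Reactants: 9 (7aR)-4,4,7a-trimethyl-5,7a-dihydro-1-benzofuran-2,6(4H,7H)-dione
Product: 10 (6S,7aR)-6-hydroxy-4,4,7a-trimethyl-5,6,7,7a-tetrahydro-1-benzofuran-2(4H)-one, (−)-loliolide
Conditions: LiBH(s-Bu)3 (1.1 equiv), THF, −78 °C; AcOH quench at −78 °C
Reagents that add atoms: none
Why: Diastereoselective ketone reduction by a bulky trialkylborohydride (equatorial attack): the planar butenolide holds O1 pseudo-equatorial, so the C7a methyl and one C4 methyl are axial on one face of ring A and block it, and hydride should enter from the opposite face to give the axial alcohol cis to the C7a methyl and trans to O1, which is 6S; at −78 °C the ketone is reduced far faster than the β,β-disubstituted butenolide or any enolisation.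

Step 8
Reactants: 10 (6S,7aR)-6-hydroxy-4,4,7a-trimethyl-5,6,7,7a-tetrahydro-1-benzofuran-2(4H)-one; 11 palmitoyl chloride
Product: 12 (6S,7aR)-4,4,7a-trimethyl-2-oxo-2,4,5,6,7,7a-hexahydro-1-benzofuran-6-yl hexadecanoate, (−)-3-O-palmitoylloliolide
Conditions: pyridine, DMAP (cat.), CH2Cl2, 0 °C to rt
Reagents that add atoms: none
Why: DMAP-catalysed acylation of a secondary alcohol with an acid chloride through the acylpyridinium ion, which is reactive enough for the hindered axial hydroxyl; the C6–O bond is not broken, so the configuration is retained, and the weak base leaves the butenolide alone.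

## Compound list

1 | 3,5-dimethylphenol | Cc1cc(C)cc(O)c1 | starting material
2 | glyoxylic acid | O=CC(=O)O | starting material
3 | rac-2-hydroxy-2-(4-hydroxy-2,6-dimethylphenyl)acetic acid | Cc1cc(O)cc(C)c1C(O)C(=O)O | intermediate
4 | 2-(4-hydroxy-2,6-dimethylphenyl)acetic acid | Cc1cc(O)cc(C)c1CC(=O)O | intermediate
5 | 2-(1-methoxy-2,6-dimethyl-4-oxocyclohexa-2,5-dien-1-yl)acetic acid | COC1(CC(=O)O)C(C)=CC(=O)C=C1C | intermediate
6 | (3aR,7aR)-3a-methoxy-4,7a-dimethyl-3,3a,7,7a-tetrahydro-1-benzofuran-2,6-dione | O=C1C=C(C)[C@]2(OC)CC(=O)O[C@]2(C)C1 | intermediate
7 | (3aR,7aR)-3a-methoxy-4,4,7a-trimethyl-6-[(trimethylsilyl)oxy]-3a,4,7,7a-tetrahydro-1-benzofuran-2(3H)-one | C[Si](C)(C)OC1=CC(C)(C)[C@]2(OC)CC(=O)O[C@]2(C)C1 | intermediate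
8 | (7aR)-4,4,7a-trimethyl-6-[(trimethylsilyl)oxy]-7,7a-dihydro-1-benzofuran-2(4H)-one | C[Si](C)(C)OC1=CC(C)(C)C2=CC(=O)O[C@]2(C)C1 | intermediate (not isolated)
9 | (7aR)-4,4,7a-trimethyl-5,7a-dihydro-1-benzofuran-2,6(4H,7H)-dione | O=C1CC(C)(C)C2=CC(=O)O[C@]2(C)C1 | intermediate
10 | (6S,7aR)-6-hydroxy-4,4,7a-trimethyl-5,6,7,7a-tetrahydro-1-benzofuran-2(4H)-one, (−)-loliolide | O[C@H]1CC(C)(C)C2=CC(=O)O[C@]2(C)C1 | intermediate
11 | palmitoyl chloride | CCCCCCCCCCCCCCCC(=O)Cl | starting material
12 | (6S,7aR)-4,4,7a-trimethyl-2-oxo-2,4,5,6,7,7a-hexahydro-1-benzofuran-6-yl hexadecanoate | CCCCCCCCCCCCCCCC(=O)O[C@H]1CC(C)(C)C2=CC(=O)O[C@]2(C)C1 | target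

## Step count and least certain steps

Total step count: 8. Longest linear sequence: 8 steps (1 to 12).

**Step 4 (key step, proposed new method).**
- Risk: the most likely failure is insufficient discrimination between the two enone arms, followed by erosion of what selectivity there is. A carboxylate is a weak nucleophile and the acceptor carbon is fully substituted, so an unselective closure through a loosely bound ion pair can compete. The product also stays in base-mediated equilibrium with 5 by β-elimination.
- Fallback (known chemistry, from 5 back to 6): closure of 5 with an achiral tertiary amine (DABCO, CH2Cl2, rt) should give racemic cis-3a-methoxy-4,7a-dimethyl-3,3a,7,7a-tetrahydro-1-benzofuran-2,6-dione F1. Preparative chromatography on a chiral stationary phase (cellulose tris(3,5-dimethylphenylcarbamate)) would separate 6 from its mirror image, (3aS,7aS)-3a-methoxy-4,7a-dimethyl-3,3a,7,7a-tetrahydro-1-benzofuran-2,6-dione F2. F2 can be returned to achiral 5 by DBU-induced β-elimination and acidification, and cyclised again.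

**Step 5.**
- Risk: failure of the methyl transfer for steric reasons, since the new quaternary C4 is formed next to the quaternary C3a. Electron transfer from the cuprate with reductive loss of the γ-methoxy group is the second concern.
- Fallback (from 4 back to 9, replacing steps 3 to 6): the methyl is delivered from a neighbouring hydroxyl.
  - Oxidation of 4 with PhI(OAc)2 in aqueous MeCN should give the quinol 2-(1-hydroxy-2,6-dimethyl-4-oxocyclohexa-2,5-dien-1-yl)acetic acid F3.
  - The lactonisation of step 4 would then give (3aR,7aR)-3a-hydroxy-4,7a-dimethyl-3,3a,7,7a-tetrahydro-1-benzofuran-2,6-dione F4.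
  - AlMe3 (excess, CH2Cl2, −78 to 0 °C) forms the aluminium alkoxide at C3a, which guides a methyl group to the adjacent C4. This is the hydroxyl-directed 1,4-addition known for para-quinols. It would give (3aR,7aR)-3a-hydroxy-4,4,7a-trimethylhexahydro-1-benzofuran-2,6-dione F5.
  - Neutral dehydration of the tertiary alcohol with Ph2S[OC(CF3)2Ph]2 (Martin sulfurane) can only go towards C3 and leads to 9.

**Step 6.**
- Risk: premature loss of the silyl group, by adventitious proton sources or by the liberated methoxide followed by proton exchange. This would expose the C6 ketone to base. The C7a–O1 bond would then open by β-elimination and, once C3a is trigonal, the material would racemise. Slow departure of methoxide from the lithium enolate is the second concern.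
- Fallback (from 7 back to 9): C6 is parked at the alcohol oxidation level.
  - Hydrolysis of 7 (dilute HCl, THF, 0 °C) gives (3aR,7aR)-3a-methoxy-4,4,7a-trimethylhexahydro-1-benzofuran-2,6-dione F6.
  - NaBH4 (MeOH, −40 °C) gives (3aR,7aR)-6-hydroxy-3a-methoxy-4,4,7a-trimethylhexahydro-1-benzofuran-2(3H)-one F7, as C6 epimers whose ratio does not matter.
  - KOt-Bu (2.2 equiv, THF, 0 °C) effects the same E1cB loss of methanol, now with no ketone present. It gives 10 together with its C6 epimer (6R,7aR)-6-hydroxy-4,4,7a-trimethyl-5,6,7,7a-tetrahydro-1-benzofuran-2(4H)-one F8.
  - Buffered Dess–Martin oxidation of the mixture converges on 9.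

**Step 1.**
- Risk: wrong regiochemistry. The para position lies between two methyl groups, so attack at an ortho position or a second hydroxyalkylation can compete.
- Fallback (from 1 back to 4, replacing steps 1 and 2): the para position is fixed by halogenation.
  - Bromination (NBS, MeCN, 0 °C) should give 4-bromo-3,5-dimethylphenol F9.
  - Protection (MOMCl, i-Pr2NEt) gives 2-bromo-5-(methoxymethoxy)-1,3-dimethylbenzene F10.
  - Cross-coupling with the Reformatsky reagent BrZnCH2CO2t-Bu (Pd(dba)2, P(t-Bu)3, THF) gives tert-butyl 2-[4-(methoxymethoxy)-2,6-dimethylphenyl]acetate F11.
  - CF3CO2H in wet CH2Cl2 removes both protecting groups and gives 4.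

## Further compounds

F1 | step 4 | racemic cis-3a-methoxy-4,7a-dimethyl-3,3a,7,7a-tetrahydro-1-benzofuran-2,6-dione | COC12CC(=O)OC1(C)CC(=O)C=C2C
F2 | step 4 | (3aS,7aS)-3a-methoxy-4,7a-dimethyl-3,3a,7,7a-tetrahydro-1-benzofuran-2,6-dione | O=C1C=C(C)[C@@]2(OC)CC(=O)O[C@@]2(C)C1
F3 | step 5 | 2-(1-hydroxy-2,6-dimethyl-4-oxocyclohexa-2,5-dien-1-yl)acetic acid | OC1(CC(=O)O)C(C)=CC(=O)C=C1C
F4 | step 5 | (3aR,7aR)-3a-hydroxy-4,7a-dimethyl-3,3a,7,7a-tetrahydro-1-benzofuran-2,6-dione | O=C1C=C(C)[C@]2(O)CC(=O)O[C@]2(C)C1
F5 | step 5 | (3aR,7aR)-3a-hydroxy-4,4,7a-trimethylhexahydro-1-benzofuran-2,6-dione | O=C1CC(C)(C)[C@]2(O)CC(=O)O[C@]2(C)C1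
F6 | step 6 | (3aR,7aR)-3a-methoxy-4,4,7a-trimethylhexahydro-1-benzofuran-2,6-dione | O=C1CC(C)(C)[C@]2(OC)CC(=O)O[C@]2(C)C1
F7 | step 6 | (3aR,7aR)-6-hydroxy-3a-methoxy-4,4,7a-trimethylhexahydro-1-benzofuran-2(3H)-one (C6 epimers) | OC1CC(C)(C)[C@]2(OC)CC(=O)O[C@]2(C)C1
F8 | step 6 | (6R,7aR)-6-hydroxy-4,4,7a-trimethyl-5,6,7,7a-tetrahydro-1-benzofuran-2(4H)-one | O[C@@H]1CC(C)(C)C2=CC(=O)O[C@]2(C)C1
F9 | step 1 | 4-bromo-3,5-dimethylphenol | Cc1cc(O)cc(C)c1Br
F10 | step 1 | 2-bromo-5-(methoxymethoxy)-1,3-dimethylbenzene | COCOc1cc(C)c(Br)c(C)c1
F11 | step 1 | tert-butyl 2-[4-(methoxymethoxy)-2,6-dimethylphenyl]acetate | COCOc1cc(C)c(CC(=O)OC(C)(C)C)c(C)c1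
A1 | alternative 1 | ethyl (Z)-2-[(2R,4S)-2-hydroxy-2,6,6-trimethyl-4-(palmitoyloxy)cyclohexylidene]acetate | CCCCCCCCCCCCCCCC(=O)O[C@H]1CC(C)(C)/C(=C/C(=O)OCC)[C@](C)(O)C1
A2 | alternative 1 | ethyl (4R,6S)-4-hydroxy-4,8-dimethyl-6-(palmitoyloxy)non-8-en-2-ynoate | CCCCCCCCCCCCCCCC(=O)O[C@@H](CC(C)=C)C[C@@](C)(O)C#CC(=O)OCC
A3 | alternative 2 | (6R,7aR)-6-(tert-butyldimethylsilyloxy)-4,4,7a-trimethyl-5,6,7,7a-tetrahydrobenzofuran-2(4H)-one | CC(C)(C)[Si](C)(C)O[C@@H]1CC(C)(C)C2=CC(=O)O[C@]2(C)C1
A4 | alternative 2 | (4R)-4-(tert-butyldimethylsilyloxy)-6,6-dimethyloct-7-yn-2-one | CC(=O)C[C@H](O[Si](C)(C)C(C)(C)C)CC(C)(C)C#C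
A5 | alternative 3 | allyl (3aS,6S,7aR)-4,4,7a-trimethyl-2-oxo-6-(palmitoyloxy)octahydrobenzofuran-3-carboxylate (C3 epimers) | CCCCCCCCCCCCCCCC(=O)O[C@H]1CC(C)(C)[C@@H]2C(C(=O)OCC=C)C(=O)O[C@]2(C)C1
A6 | alternative 3 | 1-allyl 3-[(1S,5S)-1,3,3-trimethyl-5-(palmitoyloxy)cyclohexyl] 2-diazomalonate | CCCCCCCCCCCCCCCC(=O)O[C@H]1CC(C)(C)C[C@](C)(OC(=O)C(=[N+]=[N-])C(=O)OCC=C)C1
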